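**Plan**

1. Locants (germacrane numbering): C-1 = the O–CH next to the formyl-bearing alkene carbon C-10 (CHO = C-14); C-2, C-3 = the two CH2; C-4 = spiro-epoxide carbon (CH2 = C-15); C-5 = the other O–CH; C-6/C-7 = lactone O–CH/CH; C-8 = ester carbon; C-9 = alkene CH; C-11/C-12/C-13 = lactone carbons.
2. Retrosynthesis: the C-8 ester, the 9,10-enal (from an 8,9-epoxide and a C-14 aldehyde), both epoxides, C-13, the lactone C–O bond and a helper ketone at C-2 are cleared back to bicyclic ketone 16. Then O–C-1 and C-1–C-10 are cut together while O–C-8 is re-formed, which contracts the oxygen-bridged ten-membered carbocycle to the 2,5-cis oxolane diazoketone 14. 14 is traced back (C-3–C-4 by Negishi coupling, the two alkenyl groups by ring-opening cross-metathesis, C-7–C-11 by enolate alkylation) to oxanorbornenone 1.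
3. Enabling feature: the oxane O and C-1 are followed by C-10=C-9–C-8, the O–C–C–C=C imprint of a [2,3] shift of an allyl group from an oxonium O to an adjacent ylide carbon. C-8 is linked to the same O through C-7–C-6–C-5, so O, C-5, C-6, C-7 and C-8 define an oxolane (temporary ring) that grows by three atoms (C-9, C-10, C-1).
4. Forward order: oxolane (from the oxanorbornene) → diazoketone tethered through C-4–C-3–C-2 → oxane ring (O–C-1) and ten-membered carbocycle (C-1–C-10) in one operation → C-2 ketone removed → lactone, α-methylene, two epoxides, enal, ester.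
5. Stereochemistry: the bridgeheads of 1 give C-5 and the 2,5-cis relation; exo alkylation and exo hydride give C-7 and C-6; C-1 is fixed by the cis bridge formed in the ring expansion; C-4 by epoxidation anti to the bridge; C-8 by convex-face epoxidation followed by Mitsunobu inversion; the 9,10-alkene geometry by the eight-membered ring.

Key step: step 10

Remark (assumption): ketone 1 (the "naked sugar" bicyclic ketone) and allyl ether 6 are taken as purchasable catalogue compounds, 1 as the single (1S,4S) enantiomer.

**Route**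

Step 1
Reactants: 1 (1S,4S)-7-oxabicyclo[2.2.1]hept-5-en-2-one; 2 methyl bromoacetate
Product: 3 exo-alkylated keto ester
Conditions: LiN(SiMe3)2, THF/DMPU, −78 °C; then 2, −78 → −40 °C
Reagents that add atoms: none
Why: Alkylation of the kinetic lithium enolate, which can form only on the CH2 side (the bridgehead cannot enolise) and is kept cold so that the oxygen bridge is not expelled, should occur on the convex exo face and set C-7.

Step 2
Reactants: 3 exo-alkylated keto ester
Product: 4 endo alcohol
Conditions: NaBH4, MeOH, −20 °C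
Reagents that add atoms: none
Why: Hydride reduction of a bicyclo[2.2.1]heptanone from the exo face (the side of the one-atom oxygen bridge) should give the endo alcohol and so set C-6 trans to the side chain, an arrangement in which the hydroxy ester cannot lactonise.

Step 3
Reactants: 4 endo alcohol
Product: 5 silyl ether
Conditions: TBSOTf, 2,6-lutidine, CH2Cl2, −78 → 0 °C
Reagents that add atoms: tert-butyldimethylsilyl trifluoromethanesulfonate, CC(C)(C)[Si](C)(C)OS(=O)(=O)C(F)(F)F
Why: Silylation of the hindered secondary alcohol with the silyl triflate (standard protection) masks O-6 and adds bulk beside the future C-5 vinyl group.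

Step 4
Reactants: 5 silyl ether; 6 allyl 4-methoxybenzyl ether
Product: 7 2,5-cis oxolane
Conditions: second-generation Hoveyda–Grubbs catalyst RuCl2(H2IMes)(=CH-C6H4-2-OiPr) (5 mol %), 6 (3 equiv), CH2Cl2, 40 °C
Reagents that add atoms: none
Why: Strain-driven ring-opening cross-metathesis turns the two bridgeheads into the 2,5-cis carbons of an oxolane; the alkylidene is expected to form, and to be capped by 6, at the alkene carbon remote from the bulky endo silyl ether, which leaves a vinyl group on C-5 and an (E)-allylic ether on C-8.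

Step 5
Reactants: 7 2,5-cis oxolane
Product: 8 methyl ketone
Conditions: PdCl2(quinox) [quinox = 2-(4,5-dihydro-1,3-oxazol-2-yl)quinoline] (5 mol %), AgSbF6 (12 mol %), aq. tBuOOH, CH2Cl2, 0 °C → rt
Reagents that add atoms: tert-butyl hydroperoxide, CC(C)(C)OO
Why: Wacker oxidation with the cationic quinox–palladium/hydroperoxide system should convert the only monosubstituted alkene, an allylic ether, into the Markovnikov methyl ketone and leave the 1,2-disubstituted alkene.

Step 6
Reactants: 8 methyl ketone
Product: 9 enol triflate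
Conditions: KN(SiMe3)2, THF, −78 °C; then PhNTf2
Reagents that add atoms: N-phenylbis(trifluoromethanesulfonimide), O=S(=O)(N(c1ccccc1)S(=O)(=O)C(F)(F)F)C(F)(F)F
Why: Kinetic deprotonation at the methyl group (the tertiary α-alkoxy C–H is slower) and O-sulfonylation should give the 1,1-disubstituted enol triflate.

Step 7
Reactants: 9 enol triflate; 10 (2-tert-butoxy-2-oxoethyl)zinc bromide
Product: 11 tert-butyl ester
Conditions: Pd(PPh3)4 (zerovalent palladium, 5 mol %), THF, 60 °C
Reagents that add atoms: none
Why: Negishi coupling of the alkenyl triflate with a Reformatsky reagent joins C-4 to C-3 and keeps the 4(15)-methylidene group.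

Step 8
Reactants: 11 tert-butyl ester
Product: 12 carboxylic acid
Conditions: TMSOTf, 2,6-lutidine, CH2Cl2, 0 °C; then aqueous work-up
Reagents that add atoms: none
Why: Trimethylsilyl triflate/lutidine cleaves the tert-butyl ester through its silyl ester with loss of isobutene, conditions under which the methyl ester, the silyl ether and the PMB ether should persist.

Step 9
Reactants: 12 carboxylic acid
Product: 14 diazoketone, via mixed anhydride 13 (not isolated)
Conditions: iBuOCOCl, N-methylmorpholine, THF, −20 °C; then CH2N2, Et2O, 0 °C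
Reagents that add atoms: diazomethane, C=[N+]=[N-]; isobutyl chloroformate, CC(C)COC(=O)Cl (its atoms remain only in 13)
Why: Acylation of diazomethane by the mixed carbonic anhydride (first stage of the Arndt–Eistert sequence) gives the terminal α-diazoketone under non-acidic conditions; the C-2 carbonyl is the temporary activating group for the carbene.

Step 10
Reactants: 14 diazoketone
Product: 16 ring-expanded bicyclic ketone, via oxonium ylide 15 (not isolated)
Conditions: Cu(hfacac)2 (copper bis(hexafluoroacetylacetonate), 5 mol %), CH2Cl2, reflux, slow addition of 14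
Reagents that add atoms: none
Why: The copper carbenoid formed from the diazoketone with loss of N2 is attacked by a lone pair of the oxolane oxygen through a six-membered transition state (closure of the oxane ring at O–C-1) to give the cis-fused bicyclic oxonium ylide 15; its ylide carbon C-1 then bonds to the alkene terminus C-10 while the allylic O–C-8 bond breaks in a suprafacial [2,3]-sigmatropic shift through a five-membered envelope, so the oxolane grows by three atoms into the eight-membered oxacycle and the ten-membered carbocycle appears without a macrocyclisation. The closest known reaction type is the copper-catalysed oxonium ylide formation/[2,3] rearrangement of α-vinyl cyclic ethers carrying a tethered diazoketone, which gives oxygen-bridged medium rings by three-atom ring expansion. C-1 is fixed by the tether, because the ylide carbon sits on the oxolane face that carries both the C-5 chain and the C-8 alkenyl group (2,5-cis), so the five-carbon bridge can only end up cis on the new oxane; C-10 (lost again later) follows from suprafacial transfer from C-8 with the (E)-alkene holding CH2OPMB outside the envelope; the new 8,9-alkene is Z because the eight-membered ring cannot hold an E-alkene. The step needs ylide formation to outrun insertion into the C-5–H bond and addition to the 4(15)-alkene, and the [2,3] shift to outrun a [1,2] shift; the electrophilic Cu(hfacac)2 carbenoid, the six-membered geometry for attack by the ring oxygen and the syn placement of ylide carbon and C-8 alkenyl group should secure this.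

Step 11
Reactants: 16 ring-expanded bicyclic ketone
Product: 17 C-2 alcohol
Conditions: NaBH4, MeOH, −40 °C (crude 16 used directly)
Reagents that add atoms: none
Why: Borohydride reduction of the crude ketone removes the β,γ-unsaturated carbonyl before it can move into conjugation; the carbinol configuration does not matter because this oxygen is removed in step 13.

Step 12
Reactants: 17 C-2 alcohol
Product: 18 imidazolyl thiocarbamate
Conditions: 1,1'-thiocarbonyldiimidazole, DMAP (cat.), ClCH2CH2Cl, 60 °C
Reagents that add atoms: 1,1'-thiocarbonyldiimidazole, S=C(n1ccnc1)n1ccnc1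
Why: Thioacylation of the secondary alcohol gives the thiocarbonyl derivative needed for Barton–McCombie deoxygenation.

Step 13
Reactants: 18 imidazolyl thiocarbamate
Product: 19 deoxygenated bicyclic ester
Conditions: Bu3SnH (concentrated), AIBN (cat.), toluene, 100 °C
Reagents that add atoms: none
Why: Barton–McCombie deoxygenation removes the helper oxygen; the secondary C-2 radical should be reduced by the stannane faster than it rearranges through the homoallyl/cyclopropylcarbinyl manifold, a β-alkoxy radical does not fragment, and no conjugated acceptor is yet present.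

Step 14
Reactants: 19 deoxygenated bicyclic ester
Product: 21 trans-fused lactone, via hydroxy ester 20 (not isolated)
Conditions: Bu4NF, THF, 0 °C → rt
Reagents that add atoms: none
Why: Fluoride removes the silyl group and the C-6 alkoxide closes the trans-fused γ-lactone on the methyl ester (lactonisation, possible now that C-6 and C-7 lie in the ten-membered ring).

Step 15
Reactants: 21 trans-fused lactone
Product: 24 α-methylene lactone, via Mannich base 22 (not isolated), via ammonium iodide 23 (not isolated)
Conditions: LiN(SiMe3)2, THF, −78 °C; CH2=NMe2+ I−; then MeI, MeOH, rt; then aq. NaHCO3/CH2Cl2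
Reagents that add atoms: N,N-dimethylmethyleneiminium iodide (Eschenmoser's salt), C=[N+](C)C.[I-]; iodomethane, CI (its atoms remain only in 23)
Why: α-Methylenation of the lactone by Mannich reaction of its lithium enolate with Eschenmoser's salt, N-methylation and E1cB loss of trimethylamine.

Step 16
Reactants: 24 α-methylene lactone
Product: 25 bis-epoxide
Conditions: mCPBA (2.5 equiv), NaHCO3, CH2Cl2, 0 °C → rt
Reagents that add atoms: 3-chloroperoxybenzoic acid, O=C(OO)c1cccc(Cl)c1
Why: Prilezhaev epoxidation of the two electron-rich alkenes (the α-methylene lactone is inert): the 4(15)-methylidene group should be attacked from the face away from the C-5–C-6 bond of the bridge, which gives the spiro-epoxide of the target, and the Z-8,9-alkene from its open convex face (ring atoms C-1 and C-6 shield the other), which places the C-8 oxygen opposite to the target and is corrected in step 19.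

Step 17
Reactants: 25 bis-epoxide
Product: 26 C-14 alcohol
Conditions: DDQ, CH2Cl2/pH 7 buffer, 0 °C
Reagents that add atoms: none
Why: Oxidative cleavage of the PMB ether by DDQ under buffered conditions frees the C-14 alcohol without touching the epoxides or the enoate.

Step 18
Reactants: 26 C-14 alcohol
Product: 28 8-epi hydroxy enal, via epoxy aldehyde 27 (not isolated)
Conditions: Dess–Martin periodinane, NaHCO3, CH2Cl2, 0 °C; then Et3N, rt
Reagents that add atoms: none
Why: Dess–Martin oxidation gives the β,γ-epoxy aldehyde, which opens with amine by E1cB through the C-10 enolate to the γ-hydroxy enal; the eight-membered ring allows only the ring-cis 9,10-alkene (E by CIP, as in the target) and C-8 keeps the configuration of the epoxide.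

Step 19
Reactants: 28 8-epi hydroxy enal; 29 methacrylic acid
Product: 30 target (CNP0257628.1)
Conditions: PPh3, DIAD, toluene, 0 °C → rt
Reagents that add atoms: none
Why: Mitsunobu esterification displaces the activated C-8 hydroxyl by methacrylate with inversion (SN2), which corrects C-8 and installs the ester in one operation.

**Compound list**

1 | (1S,4S)-7-oxabicyclo[2.2.1]hept-5-en-2-one | O=C1C[C@H]2C=C[C@@H]1O2 | starting material
2 | methyl bromoacetate | COC(=O)CBr | starting material
3 | methyl 2-[(1R,2R,4S)-3-oxo-7-oxabicyclo[2.2.1]hept-5-en-2-yl]acetate (side chain exo) | COC(=O)C[C@H]1C(=O)[C@@H]2C=C[C@H]1O2 | intermediate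
4 | methyl 2-[(1R,2S,3S,4S)-3-hydroxy-7-oxabicyclo[2.2.1]hept-5-en-2-yl]acetate (side chain exo, hydroxyl endo) | COC(=O)C[C@H]1[C@H](O)[C@@H]2C=C[C@H]1O2 | intermediate
5 | methyl 2-[(1R,2R,3S,4S)-3-(tert-butyldimethylsilyloxy)-7-oxabicyclo[2.2.1]hept-5-en-2-yl]acetate | COC(=O)C[C@H]1[C@H](O[Si](C)(C)C(C)(C)C)[C@@H]2C=C[C@H]1O2 | intermediate
6 | allyl 4-methoxybenzyl ether | C=CCOCc1ccc(OC)cc1 | starting material
7 | methyl 2-[(2R,3R,4S,5S)-4-(tert-butyldimethylsilyloxy)-5-ethenyl-2-[(E)-3-(4-methoxybenzyloxy)prop-1-enyl]oxolan-3-yl]acetate (2,5-cis; 4,5-cis) | COC(=O)C[C@H]1[C@H](O[Si](C)(C)C(C)(C)C)[C@H](C=C)O[C@@H]1/C=C/COCc1ccc(OC)cc1 | intermediate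
8 | oxolane of 7 with 5-acetyl in place of 5-ethenyl | COC(=O)C[C@H]1[C@H](O[Si](C)(C)C(C)(C)C)[C@H](C(C)=O)O[C@@H]1/C=C/COCc1ccc(OC)cc1 | intermediate
9 | oxolane of 7 with 5-[1-(trifluoromethylsulfonyloxy)ethenyl] | COC(=O)C[C@H]1[C@H](O[Si](C)(C)C(C)(C)C)[C@H](C(=C)OS(=O)(=O)C(F)(F)F)O[C@@H]1/C=C/COCc1ccc(OC)cc1 | intermediate
10 | (2-tert-butoxy-2-oxoethyl)zinc bromide | CC(C)(C)OC(=O)C[Zn]Br | starting material
11 | oxolane of 7 with 5-(4-tert-butoxy-4-oxobut-1-en-2-yl) | COC(=O)C[C@H]1[C@H](O[Si](C)(C)C(C)(C)C)[C@H](C(=C)CC(=O)OC(C)(C)C)O[C@@H]1/C=C/COCc1ccc(OC)cc1 | intermediate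
12 | oxolane of 7 with 5-(3-carboxyprop-1-en-2-yl) | COC(=O)C[C@H]1[C@H](O[Si](C)(C)C(C)(C)C)[C@H](C(=C)CC(=O)O)O[C@@H]1/C=C/COCc1ccc(OC)cc1 | intermediate
13 | isobutyl carbonic mixed anhydride of 12 (not isolated) | COC(=O)C[C@H]1[C@H](O[Si](C)(C)C(C)(C)C)[C@H](C(=C)CC(=O)OC(=O)OCC(C)C)O[C@@H]1/C=C/COCc1ccc(OC)cc1 | intermediate
14 | oxolane of 7 with 5-(5-diazo-4-oxopent-1-en-2-yl) | COC(=O)C[C@H]1[C@H](O[Si](C)(C)C(C)(C)C)[C@H](C(=C)CC(=O)C=[N+]=[N-])O[C@@H]1/C=C/COCc1ccc(OC)cc1 | intermediate
15 | cis-fused bicyclic oxonium ylide: oxolane O bonded to C-1, C-5 and C-8 (not isolated) | COC(=O)C[C@H]1[C@H](O[Si](C)(C)C(C)(C)C)[C@@H]2C(=C)CC(=O)[CH-][O+]2[C@@H]1/C=C/COCc1ccc(OC)cc1 | intermediate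
16 | methyl 1,5-epoxy-6-(tert-butyldimethylsilyloxy)-14-(4-methoxybenzyloxy)-2-oxo-13-norgermacra-4(15),8Z-dien-12-oate (C-1, C-5, C-6, C-7 as in the target; C-10 R) | COC(=O)C[C@@H]1/C=C\[C@H](COCc2ccc(OC)cc2)[C@@H]2O[C@H]([C@H]1O[Si](C)(C)C(C)(C)C)C(=C)CC2=O | intermediate
17 | 2-hydroxy analogue of 16 (C-2 carbinol drawn without assignment, removed in step 13) | COC(=O)C[C@@H]1/C=C\[C@H](COCc2ccc(OC)cc2)[C@@H]2O[C@H]([C@H]1O[Si](C)(C)C(C)(C)C)C(=C)CC2O | intermediate
18 | 2-O-(imidazol-1-ylthiocarbonyl) derivative of 17 | COC(=O)C[C@@H]1/C=C\[C@H](COCc2ccc(OC)cc2)[C@@H]2O[C@H]([C@H]1O[Si](C)(C)C(C)(C)C)C(=C)CC2OC(=S)n1ccnc1 | intermediate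
19 | methyl 1,5-epoxy-6-(tert-butyldimethylsilyloxy)-14-(4-methoxybenzyloxy)-13-norgermacra-4(15),8Z-dien-12-oate | COC(=O)C[C@@H]1/C=C\[C@H](COCc2ccc(OC)cc2)[C@@H]2O[C@H]([C@H]1O[Si](C)(C)C(C)(C)C)C(=C)CC2 | intermediate
20 | 6-hydroxy analogue of 19 (not isolated) | COC(=O)C[C@@H]1/C=C\[C@H](COCc2ccc(OC)cc2)[C@@H]2O[C@H]([C@H]1O)C(=C)CC2 | intermediate
21 | 1,5-epoxy-14-(4-methoxybenzyloxy)-13-norgermacra-4(15),8Z-dien-12,6-olide (trans-fused lactone) | O=C1C[C@@H]2/C=C\[C@H](COCc3ccc(OC)cc3)[C@@H]3O[C@H]([C@H]2O1)C(=C)CC3 | intermediate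
22 | 11-(dimethylaminomethyl) derivative of 21 (C-11 unassigned; not isolated) | CN(C)CC1[C@@H]2/C=C\[C@H](COCc3ccc(OC)cc3)[C@@H]3O[C@H]([C@H]2OC1=O)C(=C)CC3 | intermediate
23 | trimethylammonium iodide of 22 (not isolated) | C[N+](C)(C)CC1[C@@H]2/C=C\[C@H](COCc3ccc(OC)cc3)[C@@H]3O[C@H]([C@H]2OC1=O)C(=C)CC3.[I-] | intermediate
24 | 1,5-epoxy-14-(4-methoxybenzyloxy)germacra-4(15),8Z,11(13)-trien-12,6-olide | C=C1[C@@H]2/C=C\[C@H](COCc3ccc(OC)cc3)[C@@H]3O[C@H]([C@H]2OC1=O)C(=C)CC3 | intermediate
25 | 1,5:4,15:8,9-triepoxy-14-(4-methoxybenzyloxy)germacr-11(13)-en-12,6-olide (C-4 as in the target; 8,9-epoxide on the convex face) | C=C1[C@@H]2[C@H]3O[C@H]3[C@H](COCc4ccc(OC)cc4)[C@@H]5O[C@H]([C@H]2OC1=O)[C@]6(CO6)CC5 | intermediate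
26 | 14-hydroxy analogue of 25 | C=C1[C@@H]2[C@H]3O[C@H]3[C@H](CO)[C@@H]4O[C@H]([C@H]2OC1=O)[C@]5(CO5)CC4 | intermediate
27 | 14-oxo analogue of 25 (β,γ-epoxy aldehyde; not isolated) | C=C1[C@@H]2[C@H]3O[C@H]3[C@H](C=O)[C@@H]4O[C@H]([C@H]2OC1=O)[C@]5(CO5)CC4 | intermediate
28 | 1,5:4,15-diepoxy-8-hydroxy-14-oxogermacra-9,11(13)-dien-12,6-olide, C-8 epimer of the target alcohol | C=C1[C@@H]2[C@@H](O)/C=C(/C=O)[C@@H]3O[C@H]([C@H]2OC1=O)[C@]4(CO4)CC3 | intermediate
29 | methacrylic acid | C=C(C)C(=O)O | starting material
30 | CNP0257628.1 (8-O-methacryloyl-1,5:4,15-diepoxy-14-oxogermacra-9,11(13)-dien-12,6-olide) | C=C(C)C(=O)O[C@@H]1/C=C(/C=O)[C@H]2CC[C@@]3(CO3)[C@H](O2)[C@H]2OC(=O)C(=C)[C@@H]21 | target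

**Count and risks**

Total steps: 19. Longest linear sequence: 19 steps (from 1).

Step 10 (key step). What may go wrong: the metal carbene is diverted before or after ylide formation (insertion into the activated C-5–H bond, addition to the neighbouring 1,1-disubstituted alkene, a [1,2] instead of a [2,3] shift). Fallback: an acceptor/acceptor carbene, which is more selective for ylide formation, with the extra ester removed afterwards. It sets out from acid 12. Masamune chain extension (carbonyldiimidazole, then Mg(O2CCH2CO2Et)2, THF) should give β-keto ester F1; diazo transfer (4-acetamidobenzenesulfonyl azide, Et3N, MeCN) the diazo keto ester F2; Rh2(OAc)4 in CH2Cl2 the ring-expanded keto ester F3 by the same ylide/[2,3] sequence; and Krapcho dealkoxycarbonylation (LiCl, wet DMSO, 130 °C) removes the ester, the bridgehead C-1 being able to take its hydrogen on one face only. The fallback comes back to the route at ketone 16.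

Step 4. What may go wrong: loss of regiocontrol in carbene formation, so that the cross partner is delivered to the vinyl group on C-5 instead of C-8. Fallback: intramolecular engagement of the C-5 side through a temporary silicon tether. It sets out from alcohol 4. Chlorodimethylvinylsilane/imidazole should give vinylsilyl ether F4; ring-rearrangement metathesis in the presence of 6 (second-generation Grubbs catalyst RuCl2(H2IMes)(PCy3)(=CHPh)) closes a six-membered cyclic alkenylsiloxane onto the alkene carbon next to C-6 and leaves only the distal alkylidene for cross-metathesis with 6, giving siloxane F5; Bu4NF-induced protodesilylation frees the vinyl group and the hydroxyl in hydroxy oxolane F6; silylation as in step 3 then comes back to the route at 7.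

Step 19. What may go wrong: elimination, or failure of the SN2 displacement at the hindered allylic carbinol. Fallback: inversion by oxidation and reduction instead of substitution. It sets out from 28. Dess–Martin oxidation should give keto enal F7; Luche reduction (NaBH4, CeCl3·7H2O, MeOH, −78 °C) reduces both carbonyl groups, hydride entering C-8 from the open convex face, to give diol F8 with the target configuration at C-8; TEMPO/PhI(OAc)2 oxidises only the primary allylic alcohol to hydroxy enal F9; acylation with methacrylic anhydride/DMAP then comes back to the route at 30.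

**Further compounds**

F1 | step 10 | ethyl β-keto ester from 12 (oxolane of 7 with 5-(6-ethoxy-4,6-dioxohex-1-en-2-yl)) | COC(=O)C[C@H]1[C@H](O[Si](C)(C)C(C)(C)C)[C@H](C(=C)CC(=O)CC(=O)OCC)O[C@@H]1/C=C/COCc1ccc(OC)cc1
F2 | step 10 | α-diazo-β-keto ester of F1 | COC(=O)C[C@H]1[C@H](O[Si](C)(C)C(C)(C)C)[C@H](C(=C)CC(=O)C(=[N+]=[N-])C(=O)OCC)O[C@@H]1/C=C/COCc1ccc(OC)cc1
F3 | step 10 | 1-ethoxycarbonyl derivative of ketone 16 | COC(=O)C[C@@H]1/C=C\[C@H](COCc2ccc(OC)cc2)[C@]2(C(=O)OCC)O[C@H]([C@H]1O[Si](C)(C)C(C)(C)C)C(=C)CC2=O
F4 | step 4 | dimethyl(vinyl)silyl ether of 4 | COC(=O)C[C@H]1[C@H](O[Si](C)(C)C=C)[C@@H]2C=C[C@H]1O2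
F5 | step 4 | oxolane-fused cyclic alkenylsiloxane carrying the (E)-3-(4-methoxybenzyloxy)prop-1-enyl group | COC(=O)C[C@H]1[C@@H]2O[Si](C)(C)C=C[C@@H]2O[C@@H]1/C=C/COCc1ccc(OC)cc1
F6 | step 4 | 4-hydroxy analogue of oxolane 7 | COC(=O)C[C@H]1[C@H](O)[C@H](C=C)O[C@@H]1/C=C/COCc1ccc(OC)cc1
F7 | step 19 | 1,5:4,15-diepoxy-8,14-dioxogermacra-9,11(13)-dien-12,6-olide | C=C1[C@@H]2C(=O)/C=C(/C=O)[C@@H]3O[C@H]([C@H]2OC1=O)[C@]4(CO4)CC3
F8 | step 19 | 1,5:4,15-diepoxy-8,14-dihydroxygermacra-9,11(13)-dien-12,6-olide (C-8 as in the target) | C=C1[C@@H]2[C@H](O)/C=C(/CO)[C@@H]3O[C@H]([C@H]2OC1=O)[C@]4(CO4)CC3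
F9 | step 19 | 1,5:4,15-diepoxy-8-hydroxy-14-oxogermacra-9,11(13)-dien-12,6-olide (C-8 as in the target) | C=C1[C@@H]2[C@H](O)/C=C(/C=O)[C@@H]3O[C@H]([C@H]2OC1=O)[C@]4(CO4)CC3
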